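## Retrosynthetic overview

1. Target (ring atoms O1, C2 aryl, C3 CH2OH, C4 aroyl, C5) ⇒ its bis-O-benzyl ether ⇒ by aldehyde-selective reduction, the all-trans 4-aroyl-2-aryl-tetrahydrofuran-3-carbaldehyde.
2. Disconnect C4–C(=O)Ar: conjugate addition of an aroyl radical (from the arylglyoxylic acid, loss of CO2) to a 2-aryl-2,5-dihydrofuran-3-carbaldehyde. C3 and C4 are then set by base equilibration against C2.
3. Disconnect O1–C2 and C3–C4: amine-catalysed asymmetric oxa-Michael/aldol condensation of a cinnamaldehyde with glycolaldehyde. This forms the only new ring (the oxolane) and the first stereocentre (C2).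
4. Cinnamaldehyde ⇒ Wittig two-carbon homologation of 3-(benzyloxy)-4-methoxybenzaldehyde; keto acid ⇒ SeO2 oxidation of the matching acetophenone. Both benzene rings are bought.

Assumption: 3-(benzyloxy)-4-methoxybenzaldehyde and 1-[3-(benzyloxy)-4-methoxyphenyl]ethan-1-one are bought as such (catalogue benzyl ethers of isovanillin and of 3-hydroxy-4-methoxyacetophenone).

## Route

Step 1
Reactants: 1 3-(benzyloxy)-4-methoxybenzaldehyde; 2 (triphenylphosphoranylidene)acetaldehyde
Product: 3 (E)-3-[3-(benzyloxy)-4-methoxyphenyl]prop-2-enal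
Conditions: 2 (1.1 equiv), PhMe, 80 °C
Reagents that add atoms: none
Why: Wittig olefination with the formyl-stabilised ylide gives the (E)-cinnamaldehyde selectively, and no stereocentre is formed.

Step 2
Reactants: 3 (E)-3-[3-(benzyloxy)-4-methoxyphenyl]prop-2-enal; 4 1,4-dioxane-2,5-diol (glycolaldehyde dimer)
Product: 8 (R)-2-[3-(benzyloxy)-4-methoxyphenyl]-2,5-dihydrofuran-3-carbaldehyde, via glycolaldehyde monomer 5 (not isolated), via oxa-Michael adduct 6 (not isolated), via aldol adduct 7 (not isolated)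
Conditions: (S)-2-[diphenyl(trimethylsilyloxy)methyl]pyrrolidine (20 mol %), PhCO2H (20 mol %), 4 (0.75 equiv, in portions), CHCl3, rt
Reagents that add atoms: none
Why: Proposed new method: an amine-catalysed asymmetric oxa-Michael/aldol condensation that uses glycolaldehyde as the O–C–C(=O) partner; the hydroxyl of glycolaldehyde adds to C-β of the (E, s-trans) iminium ion of 3 on the Si face, because the Re face is blocked by the CPh2OSiMe3 group of the (S)-catalyst (the same facial sense in which carbon and sulfur nucleophiles add to cinnamaldehyde iminium ions of this catalyst), and this fixes C2; the resulting enamine closes the ring by a 5-exo aldol onto the tethered aldehyde, and E1cB loss of water gives the α-branched enal 8, which no longer forms an iminium ion readily, so racemisation by retro-oxa-Michael (the reverse of a 5-endo closure) is shut off; the closest known reaction types are the diarylprolinol silyl ether catalysed sulfa-Michael/aldol condensation of enals with 1,4-dithiane-2,5-diol to 2,5-dihydrothiophene-3-carbaldehydes, the oxa-Michael/aldol condensation of enals with salicylaldehydes to 2H-chromene-3-carbaldehydes, and the oxa-Michael/aldol cascade of enals with dihydroxyacetone dimer.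

Step 3
Reactants: 9 1-[3-(benzyloxy)-4-methoxyphenyl]ethan-1-one
Product: 10 2-[3-(benzyloxy)-4-methoxyphenyl]-2-oxoacetic acid
Conditions: SeO2 (2 equiv), pyridine, 110 °C; then aq. HCl
Reagents that add atoms: selenium dioxide SeO2, O=[Se]=O
Why: Riley-type SeO2 oxidation of an aryl methyl ketone in pyridine runs through the arylglyoxal to the arylglyoxylic acid, and no stereocentre is involved.

Step 4
Reactants: 8 (R)-2-[3-(benzyloxy)-4-methoxyphenyl]-2,5-dihydrofuran-3-carbaldehyde; 10 2-[3-(benzyloxy)-4-methoxyphenyl]-2-oxoacetic acid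
Product: 12 (2S,3S,4S)-4-[3-(benzyloxy)-4-methoxybenzoyl]-2-[3-(benzyloxy)-4-methoxyphenyl]tetrahydrofuran-3-carbaldehyde, via kinetic epimer mixture 11 (not isolated)
Conditions: 10 (1.5 equiv), [Ir(dF(CF3)ppy)2(dtbbpy)]PF6 (1 mol %), K2HPO4 (1.2 equiv), DMSO, blue LEDs, rt; then DBU (0.5 equiv), PhMe, 50 °C
Reagents that add atoms: none
Why: Photoredox decarboxylative acyl-radical conjugate addition (Giese reaction): the excited iridium complex oxidises the α-keto carboxylate, CO2 is lost, the nucleophilic aroyl radical adds to C4 (the β-carbon of the enal) and reduction/protonation of the α-formyl radical gives 11; C2 is untouched, and because C3 (α to CHO) and C4 (α to the aryl ketone) are both enolisable, DBU equilibrates the mixture to the all-trans isomer 12 (2,3-trans and 3,4-trans), ring opening by E1cB being the disfavoured reverse of a 5-endo-trig closure.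

Step 5
Reactants: 12 (2S,3S,4S)-4-[3-(benzyloxy)-4-methoxybenzoyl]-2-[3-(benzyloxy)-4-methoxyphenyl]tetrahydrofuran-3-carbaldehyde
Product: 13 {(2S,3R,4S)-4-[3-(benzyloxy)-4-methoxybenzoyl]-2-[3-(benzyloxy)-4-methoxyphenyl]tetrahydrofuran-3-yl}methanol
Conditions: NaBH4 (0.5 equiv), EtOH/CH2Cl2 3:7, −78 °C; aq. NH4Cl
Reagents that add atoms: none
Why: Chemoselective borohydride reduction, in which the aldehyde reacts far faster at −78 °C than the hindered, electron-rich aryl ketone; the stereocentres are untouched (the C3 descriptor changes only by priority) and the 3,4-trans hydroxy ketone cannot close to a hemiketal.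

Step 6
Reactants: 13 {(2S,3R,4S)-4-[3-(benzyloxy)-4-methoxybenzoyl]-2-[3-(benzyloxy)-4-methoxyphenyl]tetrahydrofuran-3-yl}methanol
Product: 14 {(2S,3R,4S)-4-(3-hydroxy-4-methoxybenzoyl)-2-(3-hydroxy-4-methoxyphenyl)tetrahydrofuran-3-yl}methanol (CNP0234761.1)
Conditions: H2 (1 atm), 10% Pd/C, EtOAc, rt, stopped after uptake of 2 equiv
Reagents that add atoms: none
Why: Catalytic hydrogenolysis of the two aryl benzyl ethers is much faster under neutral conditions at 1 atm than reduction of the electron-rich aryl ketone or cleavage of the cyclic benzylic C2–O bond, and no stereocentre is touched.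

## Compound list

1 | 3-(benzyloxy)-4-methoxybenzaldehyde | COc1ccc(C=O)cc1OCc1ccccc1 | starting material
2 | (triphenylphosphoranylidene)acetaldehyde | O=CC=P(c1ccccc1)(c1ccccc1)c1ccccc1 | starting material
3 | (E)-3-[3-(benzyloxy)-4-methoxyphenyl]prop-2-enal | COc1ccc(/C=C/C=O)cc1OCc1ccccc1 | intermediate
4 | 1,4-dioxane-2,5-diol (glycolaldehyde dimer) | OC1COC(O)CO1 | starting material
5 | glycolaldehyde monomer (2-hydroxyacetaldehyde) | OCC=O | intermediate
6 | (S)-3-[3-(benzyloxy)-4-methoxyphenyl]-3-(2-oxoethoxy)propanal (oxa-Michael adduct) | O=CC[C@H](OCC=O)c1ccc(OC)c(OCc2ccccc2)c1 | intermediate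
7 | (2S)-2-[3-(benzyloxy)-4-methoxyphenyl]-4-hydroxytetrahydrofuran-3-carbaldehyde (aldol adduct, epimers at C3 and C4) | O=CC1C(O)CO[C@@H]1c1ccc(OC)c(OCc2ccccc2)c1 | intermediate
8 | (R)-2-[3-(benzyloxy)-4-methoxyphenyl]-2,5-dihydrofuran-3-carbaldehyde | O=CC1=CCO[C@@H]1c1ccc(OC)c(OCc2ccccc2)c1 | intermediate
9 | 1-[3-(benzyloxy)-4-methoxyphenyl]ethan-1-one | CC(=O)c1ccc(OC)c(OCc2ccccc2)c1 | starting material
10 | 2-[3-(benzyloxy)-4-methoxyphenyl]-2-oxoacetic acid | O=C(O)C(=O)c1ccc(OC)c(OCc2ccccc2)c1 | intermediate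
11 | (2S)-4-[3-(benzyloxy)-4-methoxybenzoyl]-2-[3-(benzyloxy)-4-methoxyphenyl]tetrahydrofuran-3-carbaldehyde (kinetic mixture of epimers at C3 and C4) | COc1ccc(C(=O)C2CO[C@H](c3ccc(OC)c(OCc4ccccc4)c3)C2C=O)cc1OCc1ccccc1 | intermediate
12 | (2S,3S,4S)-4-[3-(benzyloxy)-4-methoxybenzoyl]-2-[3-(benzyloxy)-4-methoxyphenyl]tetrahydrofuran-3-carbaldehyde (all-trans) | COc1ccc(C(=O)[C@@H]2CO[C@H](c3ccc(OC)c(OCc4ccccc4)c3)[C@H]2C=O)cc1OCc1ccccc1 | intermediate
13 | {(2S,3R,4S)-4-[3-(benzyloxy)-4-methoxybenzoyl]-2-[3-(benzyloxy)-4-methoxyphenyl]tetrahydrofuran-3-yl}methanol | COc1ccc(C(=O)[C@@H]2CO[C@H](c3ccc(OC)c(OCc4ccccc4)c3)[C@H]2CO)cc1OCc1ccccc1 | intermediate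
14 | {(2S,3R,4S)-4-(3-hydroxy-4-methoxybenzoyl)-2-(3-hydroxy-4-methoxyphenyl)tetrahydrofuran-3-yl}methanol | COc1ccc(C(=O)[C@@H]2CO[C@H](c3ccc(OC)c(O)c3)[C@H]2CO)cc1O | target

## Step count and risks

Total steps: 6. Longest linear sequence: 5 (steps 1, 2, 4, 5, 6).

Most likely to fail, first: step 2, the proposed new cascade. The hydroxyl of glycolaldehyde is a weak and reversible oxa-Michael donor, glycolaldehyde can condense with itself, the ee may be eroded, and 8 can oxidise in air to the furan. The fallback uses known chemistry only, sets out from 1 and comes back at 8. The stereocentre is set by oxazaborolidine-catalysed ketone reduction and the ring is closed by metathesis. Addition of ethynylmagnesium bromide to 1 gives racemic 1-[3-(benzyloxy)-4-methoxyphenyl]prop-2-yn-1-ol F1. MnO2 oxidation gives 1-[3-(benzyloxy)-4-methoxyphenyl]prop-2-yn-1-one F2. CBS reduction ((R)-Me-CBS oxazaborolidine, catecholborane, −78 °C, aryl as the large group) gives (S)-1-[3-(benzyloxy)-4-methoxyphenyl]prop-2-yn-1-ol F3. NaH and allyl bromide give 2-(benzyloxy)-1-methoxy-4-[(1S)-1-(prop-2-en-1-yloxy)prop-2-yn-1-yl]benzene F4. Ring-closing enyne metathesis (second-generation Grubbs catalyst, ethylene 1 atm, CH2Cl2, 40 °C) gives (S)-2-[3-(benzyloxy)-4-methoxyphenyl]-3-ethenyl-2,5-dihydrofuran F5. Dihydroxylation of the unhindered terminal vinyl group in preference to the trisubstituted ring alkene (OsO4 2 mol %, NMO 1.0 equiv, acetone/H2O, 0 °C) gives 1-{(2R)-2-[3-(benzyloxy)-4-methoxyphenyl]-2,5-dihydrofuran-3-yl}ethane-1,2-diol F6, and glycol cleavage with NaIO4 (THF/H2O, 0 °C) gives 8.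

Second: step 4. The aroyl radical may add slowly to the hindered, α-branched cyclic enal, radicals may abstract the doubly activated C2–H or C5–H of 8 (leading to the furan), and epimerisation at C4 may be incomplete. The fallback sets out from 8 and comes back at 12. It changes the acyl donor and the way the radical is made, to a thermal chain without photocatalyst, base or carboxylate. Se-phenyl 3-(benzyloxy)-4-methoxybenzenecarboselenoate F7 (from commercial 3-(benzyloxy)-4-methoxybenzoic acid, PhSeSePh, Bu3P) is added to 8 with (Me3Si)3SiH and AIBN in benzene at 80 °C. The same DBU equilibration then gives 12.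

Third: step 5. The aryl ketone may be partly reduced, or C4 may epimerise under the basic hydride. The fallback sets out from 12 and comes back at 13. Both carbonyl groups are reduced with excess NaBH4 (MeOH, 0 °C) to [3-(benzyloxy)-4-methoxyphenyl]{(3S,4R,5S)-5-[3-(benzyloxy)-4-methoxyphenyl]-4-(hydroxymethyl)oxolan-3-yl}methanol F8 (carbinol epimers). Activated MnO2 (CH2Cl2, rt) then re-oxidises only the electron-rich secondary benzylic alcohol, leaves the primary alcohol, and gives 13.

## Further compounds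

F1 | step 2 | racemic 1-[3-(benzyloxy)-4-methoxyphenyl]prop-2-yn-1-ol | C#CC(O)c1ccc(OC)c(OCc2ccccc2)c1
F2 | step 2 | 1-[3-(benzyloxy)-4-methoxyphenyl]prop-2-yn-1-one | C#CC(=O)c1ccc(OC)c(OCc2ccccc2)c1
F3 | step 2 | (S)-1-[3-(benzyloxy)-4-methoxyphenyl]prop-2-yn-1-ol | C#C[C@H](O)c1ccc(OC)c(OCc2ccccc2)c1
F4 | step 2 | 2-(benzyloxy)-1-methoxy-4-[(1S)-1-(prop-2-en-1-yloxy)prop-2-yn-1-yl]benzene | C#C[C@H](OCC=C)c1ccc(OC)c(OCc2ccccc2)c1
F5 | step 2 | (S)-2-[3-(benzyloxy)-4-methoxyphenyl]-3-ethenyl-2,5-dihydrofuran | C=CC1=CCO[C@@H]1c1ccc(OC)c(OCc2ccccc2)c1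
F6 | step 2 | 1-{(2R)-2-[3-(benzyloxy)-4-methoxyphenyl]-2,5-dihydrofuran-3-yl}ethane-1,2-diol (carbinol epimers) | OCC(O)C1=CCO[C@@H]1c1ccc(OC)c(OCc2ccccc2)c1
F7 | step 4 | Se-phenyl 3-(benzyloxy)-4-methoxybenzenecarboselenoate | O=C([Se]c1ccccc1)c1ccc(OC)c(OCc2ccccc2)c1
F8 | step 5 | [3-(benzyloxy)-4-methoxyphenyl]{(3S,4R,5S)-5-[3-(benzyloxy)-4-methoxyphenyl]-4-(hydroxymethyl)oxolan-3-yl}methanol (carbinol epimers) | COc1ccc(C(O)[C@@H]2CO[C@H](c3ccc(OC)c(OCc4ccccc4)c3)[C@H]2CO)cc1OCc1ccccc1
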